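## Structural features

Pakyonol is a macrocyclic bis(bibenzyl): four benzene rings are joined into a 20-membered ring by two diaryl ether oxygens and two CH2–CH2 bridges. Ring A is a 1,3,4-trisubstituted anisole (bridge carbon at C1, ether oxygen at C3, OMe at C4) and ring B is a para-phenylene. Ring C is a 1,3,4-trisubstituted phenol (bridge at C1, free OH at C3, ether oxygen to ring D at C4) and ring D is a meta-phenylene. The target has no stereocenter and no alkene, so no stereocenters stand next to each other; the only stereochemical element in the route is a transient alkene geometry. The fragile points are the electron-rich free phenol of ring C and, in the intermediates, the aryl iodide, the aldehydes and the styrene. The real difficulty is twofold: each diaryl ether is unsymmetrical and sits ortho to a second oxygen substituent, and a 20-membered ring holding two rigid para-phenylenes must be closed against oligomerization. The key step exploits the two-carbon bridge between C3 of ring D and C1 of ring A. Both rings are meta-linked, so an E-CH=CH unit can be accommodated there, and the bond from the ring D carbon to the terminal vinyl carbon on ring A can be made by aryl–vinyl coupling and the alkene hydrogenated afterwards.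

## Logic of the disconnections

**17 from 16.** No skeletal bond is cut. The saturated bridge between rings D and A is taken back to an E-alkene and the ring C hydroxyl to a benzyl ether. This creates the retron for an aryl–vinyl coupling. Benzyl is preferred to an acetal protecting group because one hydrogenation then saturates the bridge and frees the phenol, which saves a step and avoids chloromethyl methyl ether. The forward step must reduce a stilbene and cleave one O–CH2Ph bond while two diaryl ethers and the methyl ether stay intact.

**16 from 15.** The bond between C3 of ring D and the adjacent bridge carbon is cut. It lies between the two meta-linked rings, where a rigid E-alkene can be tolerated, and its two ends (C–I and vinyl) are inert to everything used earlier. The macrocycle opens to a linear chain of four rings. The forward step must arylate the terminal alkene carbon, not the internal one, and must beat intermolecular coupling.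

**15 from 14.** The C=C bond of the vinyl group is cut back to a formyl group. A vinyl group could not be carried through the earlier alkene reduction, whereas the formyl group arrives with ring A at no cost. The forward methylenation must use a preformed ylide so that no strong base meets the C–I bond.

**14 from 12 and 13.** The bond between the ether oxygen and C3 of ring A is cut. This carbon is meta to the formyl group and cannot be reached by SNAr, so an oxidative copper coupling of the arylboron compound 13 at room temperature is chosen. It leaves the C–I bond untouched. Ring A is removed as one commercial piece. The forward step has to transfer an aryl group that carries an ortho methoxy group, and the ring B hydroxyl of 12 must be the only free OH, which the benzyl ether on ring C guarantees.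

**12 from 11, and 11 from 4 and 8 (through 9 and 10).** The saturated bridge between rings B and C is taken back to an alkene, and the alkene is cut into a formyl group on ring C and a phosphorus ylide on the benzylic carbon of ring B. This halves the molecule. The reduction must spare C–I and O–CH2Ph, which rules out catalytic hydrogenation and calls for diimide. The alkene geometry is irrelevant. The ring B oxygen needs a silyl group only while the ylide exists, so it is removed in the same flask.

**4 from 2 and 3; 2 from 1.** The bond between the ether oxygen and C4 of ring C is cut. This carbon is para to the formyl group, so fluoride displacement by the phenoxide of 3 is available without any metal, and the iodine of ring D comes in already in its meta position. Benzylation of 1 prevents a deactivating phenoxide on the electrophile. The forward step must tolerate an alkoxy group ortho to the fluoride.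

**8 from 7, 6 and 5.** The C–P bond, then the benzylic C–H (reduction of a formyl group), then the O–Si bond are undone. Each step is a one-group change on a simple para-substituted benzene. The only demand is that the silyl ether survive hydride and mild acid.

## Other disconnections considered

**Alternative 1:** The cut is the ether bond between the ring B oxygen and C3 of ring A.
- Forward step: the open-chain bis-phenol A2 carries ring A as a 2,6-dibromophenol and ring B as a 2,6-dichlorophenol. Tl(NO3)3 (trivalent thallium) would oxidize the more easily oxidized dibromophenol, the ring B phenol oxygen would add to its ortho carbon, and Zn in the same flask would reduce the bromodienone to the macrocyclic bromophenol A1.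
- In its favour: it follows the presumed biosynthesis. It makes the ortho-oxygenated diaryl ether and the 20-membered ring in one operation without an arylmetal. It releases the ring A oxygen as a free phenol exactly where the methyl group is needed.
- Against it here: a highly toxic thallium salt is needed in stoichiometric amount. The direction of coupling rests only on the different oxidation potentials of two similar halophenols, so oxidation of the wrong ring or C–C coupling would give isomers. Four halogens must be installed and later removed, and a methylation is added.
- Comparison: on structure the two plans are equal, since each closes the same ring at a flexible point. On mechanism the chosen plan is better, because C–I and vinyl are two uniquely defined sites. On step economy they are about equal: the late copper coupling is saved, but halogenations and a two-step end game (methylation, global hydrogenolysis) are added. Forming the hindered ether and the ring together is a point on which this alternative is the better one.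

**Alternative 2:** The cut is the bond between the ring D oxygen and C4 of ring C, with ring C held back as a cyclohexenone.
- Forward step: in the bromo enone A4 the ring D phenoxide would displace bromide from C6 of the 3-substituted cyclohex-2-enone in an intramolecular SN2 reaction. This would give the racemic macrocyclic aryloxy enone A3. Dehydrogenation would then aromatize ring C and turn the carbonyl into the phenol.
- In its favour: the ether is made by alkylation, not arylation, so no metal is needed. The ring C hydroxyl appears with the right regiochemistry and without a protecting group. The sp3 carbons make the open chain more flexible at the moment of closure.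
- Against it here: a base, a phenoxide and an alpha-bromo ketone open several ionic side paths (dehydrobromination to a phenol that lacks the ether, enolization, Favorskii-type rearrangement). The electrophile is a secondary bromide in a macrocyclic SN2. A regioselective alpha-prime bromination and a final oxidation on an electron-rich macrocycle are required. The new stereocenter is irrelevant because aromatization erases it.
- Comparison: on structure this alternative is the better one (less strain at closure, no protecting group on ring C). On mechanism the chosen plan is safer. On step economy they are roughly equal, because building the cyclohexenone and aromatizing it costs what the Wittig and diimide steps cost.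

**Alternative 3:** The cut is the bond between C1 of ring A and the bridge carbon.
- Forward step: the arylacetyl chloride A6 on ring D would be ionized by SnCl4 at high dilution and would acylate ring A para to the methoxy group. This would give the macrocyclic ketone A5, in which ring C is deactivated as its mesylate. Deoxygenation of the ketone and cleavage of the mesylate would follow.
- In its favour: it closes the same meta–meta bridge as the chosen plan, and ring A needs no handle at all. Ring A enters as a plain 2-methoxyphenyl ether, so neither a boronic acid nor an iodide nor a methylenation is required and the precursor is probably shorter. The reagents are cheap.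
- Against it here: the site of attack is set only by electronic bias. Ring A has two para-directing oxygens, and rings B and D are activated aryl ethers as well. Arylacetyl chlorides can lose HCl to ketenes. The end game needs two steps where the chosen plan needs one.
- Comparison: on structure the plans are equal. On mechanism the chosen plan is better, because functional groups and not relative nucleophilicity fix the site. On step economy before the ring closure this alternative is the better one, and after it the worse.

Key step: step 10

Remark: 15 and 16 map atom for atom onto 17 (same 20-membered ring, ether oxygens ortho to OMe on ring A and ortho to the protected OH on ring C), so neither skeleton needs correction and only the protecting group on the ring C oxygen is changed to benzyl; 11 is carried on as an E/Z mixture because both isomers give 12.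

## Route

Step 1
Reactants: 1 4-fluoro-3-hydroxybenzaldehyde
Product: 2 3-(benzyloxy)-4-fluorobenzaldehyde
Conditions: BnBr, K2CO3, DMF, rt
Reagents that add atoms: benzyl bromide, BrCc1ccccc1
Why: Williamson ether synthesis on an acidic phenol; the benzyl group stops the ring C oxygen from becoming a deactivating phenoxide in step 2 and is removed in step 11 by the hydrogenation that saturates the bridge.

Step 2
Reactants: 2 3-(benzyloxy)-4-fluorobenzaldehyde; 3 3-iodophenol
Product: 4 3-(benzyloxy)-4-(3-iodophenoxy)benzaldehyde
Conditions: K2CO3, DMF, 130 °C
Reagents that add atoms: none
Why: SNAr (addition–elimination through a Meisenheimer intermediate): the fluoride para to the formyl group is displaced by the phenoxide of 3. No transition metal is present, so the C–I bond is not touched.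

Step 3
Reactants: 5 4-hydroxybenzaldehyde
Product: 6 4-[(triisopropylsilyl)oxy]benzaldehyde
Conditions: i-Pr3SiCl, imidazole, DMF, rt
Reagents that add atoms: chlorotriisopropylsilane, CC(C)[Si](Cl)(C(C)C)C(C)C
Why: Silylation of a phenol; the bulky triisopropylsilyl ether is chosen because it should withstand borohydride in alcohol, mild acid and the amide base of step 6.

Step 4
Reactants: 6 4-[(triisopropylsilyl)oxy]benzaldehyde
Product: 7 {4-[(triisopropylsilyl)oxy]phenyl}methanol
Conditions: NaBH4, EtOH/THF, 0 °C
Reagents that add atoms: none
Why: Hydride reduction of an aromatic aldehyde to the benzylic alcohol; nothing else in 6 is reducible.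

Step 5
Reactants: 7 {4-[(triisopropylsilyl)oxy]phenyl}methanol
Product: 8 triphenyl{4-[(triisopropylsilyl)oxy]benzyl}phosphonium bromide
Conditions: Ph3P·HBr, MeCN, 50 °C
Reagents that add atoms: triphenylphosphine hydrobromide, [Br-].[PH+](c1ccccc1)(c1ccccc1)c1ccccc1
Why: Acid-promoted substitution of an electron-rich benzylic alcohol: protonation and loss of water give a benzylic cation stabilized by the para oxygen, which triphenylphosphine captures. Aryl silyl ethers tolerate this mild acid.

Step 6
Reactants: 8 triphenyl{4-[(triisopropylsilyl)oxy]benzyl}phosphonium bromide; 4 3-(benzyloxy)-4-(3-iodophenoxy)benzaldehyde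
Product: 11 4-{2-[3-(benzyloxy)-4-(3-iodophenoxy)phenyl]ethenyl}phenol (E/Z mixture), via ylide 9 (not isolated), via silyl stilbene 10 (not isolated)
Conditions: NaN(SiMe3)2, THF, −78 to 0 °C; then 4, 0 °C to rt; then n-Bu4NF, rt; aqueous work-up
Reagents that add atoms: none
Why: Wittig reaction of a semi-stabilized ylide that is preformed with a slight deficit of base, so no strong base meets the aryl iodide. Fluoride then cleaves the aryl silyl ether in the same flask; the alkene geometry is immaterial.

Step 7
Reactants: 11 4-{2-[3-(benzyloxy)-4-(3-iodophenoxy)phenyl]ethenyl}phenol (E/Z mixture)
Product: 12 4-{2-[3-(benzyloxy)-4-(3-iodophenoxy)phenyl]ethyl}phenol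
Conditions: TsNHNH2, NaOAc, THF/H2O, reflux
Reagents that add atoms: none
Why: Diimide reduction: diimide formed by loss of sulfinate from the tosylhydrazide transfers two hydrogens to the alkene in a concerted syn step. It leaves C–I and O–CH2Ph alone, which hydrogen over palladium would not.

Step 8
Reactants: 12 4-{2-[3-(benzyloxy)-4-(3-iodophenoxy)phenyl]ethyl}phenol; 13 (5-formyl-2-methoxyphenyl)boronic acid
Product: 14 3-(4-{2-[3-(benzyloxy)-4-(3-iodophenoxy)phenyl]ethyl}phenoxy)-4-methoxybenzaldehyde
Conditions: Cu(OAc)2, pyridine, 4 Å MS, CH2Cl2, air, rt, excess 13
Reagents that add atoms: none
Why: Chan–Lam coupling: the aryl group passes from boron to divalent copper that already carries the phenoxide, and after oxidation to trivalent copper the C–O bond forms by reductive elimination. No low-valent metal is present at room temperature, so aryl iodide and aldehyde are inert; the excess of 13 offsets the slow transfer of an ortho-substituted aryl group.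

Step 9
Reactants: 14 3-(4-{2-[3-(benzyloxy)-4-(3-iodophenoxy)phenyl]ethyl}phenoxy)-4-methoxybenzaldehyde
Product: 15 2-(benzyloxy)-4-{2-[4-(5-ethenyl-2-methoxyphenoxy)phenyl]ethyl}-1-(3-iodophenoxy)benzene
Conditions: Ph3PCH3Br, KOt-Bu, THF, 0 °C to rt
Reagents that add atoms: methyltriphenylphosphonium bromide, C[P+](c1ccccc1)(c1ccccc1)c1ccccc1.[Br-]
Why: Wittig methylenation of a non-enolizable aromatic aldehyde with a preformed ylide; no other group in 14 is electrophilic towards it.

Step 10
Reactants: 15 2-(benzyloxy)-4-{2-[4-(5-ethenyl-2-methoxyphenoxy)phenyl]ethyl}-1-(3-iodophenoxy)benzene
Product: 16 macrocyclic E-stilbene (benzyl ether of dehydropakyonol)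
Conditions: Pd(OAc)2 (0.2 equiv), P(o-tol)3 (0.4 equiv), n-Bu4NBr, K2CO3, DMF, 90 °C, slow addition by syringe pump to about 1 mM
Reagents that add atoms: none
Why: This is a Mizoroki–Heck reaction run as a macrocyclization, the closest known type being Heck closures of macrocyclic stilbenes and cinnamates. Pd(OAc)2 is reduced by the phosphine to zerovalent palladium, which inserts into the C–I bond of ring D; the resulting arylpalladium iodide (divalent palladium) binds the vinyl group of ring A and adds across it in syn fashion, the aryl group going to the terminal CH2. Bond rotation and syn beta-hydride elimination release the alkene, and K2CO3 takes up HI to return zerovalent palladium. The 20-membered ring is closed in the endo mode (20-endo-trig), both alkene carbons lying in the new ring. No stereocenter is formed; the E geometry follows from the lower-energy rotamer in the elimination, with the two aryl groups anti, and it fits because rings D and A are both meta-linked. Arylation at the terminal carbon (1,2-diarylethene, not the 1,1-isomer) is secured by the neutral pathway: halide stays on palladium, the phosphine is monodentate and no silver salt or triflate is present, so sterics direct the aryl group to the unsubstituted carbon even of this electron-rich styrene. Slow addition to high dilution favours ring closure over oligomerization, and chemoselectivity is inherent because C–I and vinyl are the only groups in 15 that react with palladium.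

Step 11
Reactants: 16 macrocyclic E-stilbene (benzyl ether of dehydropakyonol)
Product: 17 pakyonol
Conditions: H2 (1 atm), 10% Pd/C, EtOAc/MeOH, rt
Reagents that add atoms: none
Why: Heterogeneous catalytic hydrogenation saturates the stilbene and hydrogenolysis cleaves the benzylic C–O bond in the same operation. Diaryl ethers and the aryl methyl ether are stable at 1 atm and room temperature, and no stereocenter is created.

## Compound list

1 | 4-fluoro-3-hydroxybenzaldehyde | O=Cc1ccc(F)c(O)c1 | starting material
2 | 3-(benzyloxy)-4-fluorobenzaldehyde | O=Cc1ccc(F)c(OCc2ccccc2)c1 | intermediate
3 | 3-iodophenol | Oc1cccc(I)c1 | starting material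
4 | 3-(benzyloxy)-4-(3-iodophenoxy)benzaldehyde | O=Cc1ccc(Oc2cccc(I)c2)c(OCc2ccccc2)c1 | intermediate
5 | 4-hydroxybenzaldehyde | O=Cc1ccc(O)cc1 | starting material
6 | 4-[(triisopropylsilyl)oxy]benzaldehyde | O=Cc1ccc(O[Si](C(C)C)(C(C)C)C(C)C)cc1 | intermediate
7 | {4-[(triisopropylsilyl)oxy]phenyl}methanol | OCc1ccc(O[Si](C(C)C)(C(C)C)C(C)C)cc1 | intermediate
8 | triphenyl{4-[(triisopropylsilyl)oxy]benzyl}phosphonium bromide | CC(C)[Si](Oc1ccc(C[P+](c2ccccc2)(c2ccccc2)c2ccccc2)cc1)(C(C)C)C(C)C.[Br-] | intermediate
9 | triphenyl{4-[(triisopropylsilyl)oxy]benzylidene}phosphorane (ylide, formed in the flask) | CC(C)[Si](Oc1ccc(C=P(c2ccccc2)(c2ccccc2)c2ccccc2)cc1)(C(C)C)C(C)C | intermediate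
10 | 2-(benzyloxy)-1-(3-iodophenoxy)-4-{2-[4-(triisopropylsilyloxy)phenyl]ethenyl}benzene (E/Z mixture, formed in the flask) | CC(C)[Si](Oc1ccc(C=Cc2ccc(Oc3cccc(I)c3)c(OCc3ccccc3)c2)cc1)(C(C)C)C(C)C | intermediate
11 | 4-{2-[3-(benzyloxy)-4-(3-iodophenoxy)phenyl]ethenyl}phenol (E/Z mixture) | Oc1ccc(C=Cc2ccc(Oc3cccc(I)c3)c(OCc3ccccc3)c2)cc1 | intermediate
12 | 4-{2-[3-(benzyloxy)-4-(3-iodophenoxy)phenyl]ethyl}phenol | Oc1ccc(CCc2ccc(Oc3cccc(I)c3)c(OCc3ccccc3)c2)cc1 | intermediate
13 | (5-formyl-2-methoxyphenyl)boronic acid | COc1ccc(C=O)cc1B(O)O | starting material
14 | 3-(4-{2-[3-(benzyloxy)-4-(3-iodophenoxy)phenyl]ethyl}phenoxy)-4-methoxybenzaldehyde | COc1ccc(C=O)cc1Oc1ccc(CCc2ccc(Oc3cccc(I)c3)c(OCc3ccccc3)c2)cc1 | intermediate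
15 | 2-(benzyloxy)-4-{2-[4-(5-ethenyl-2-methoxyphenoxy)phenyl]ethyl}-1-(3-iodophenoxy)benzene (open-chain iodo styrene) | COc1ccc(C=C)cc1Oc1ccc(CCc2ccc(Oc3cccc(I)c3)c(OCc3ccccc3)c2)cc1 | intermediate
16 | macrocyclic E-stilbene: 20-membered ring in which C3 of ring D and C1 of ring A are joined by E-CH=CH, ring C as benzyl ether | COc1ccc(/C=C/c2cccc(Oc3ccc(CCc4ccc(O5)cc4)cc3OCc3ccccc3)c2)cc15 | intermediate
17 | pakyonol | COc1ccc2cc1Oc1ccc(cc1)CCc1ccc(c(O)c1)Oc1cccc(c1)CC2 | target

## Step count and risks

Total step count: 11. Longest linear sequence: 9 steps (from 5 through steps 3 to 11); the second branch (1 to 4) has 2 steps.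

**Step 10 (key step).** Intermolecular Heck coupling may outrun ring closure, because the two termini are kept apart by two para-phenylenes and the closing transition state is strained. The catalyst may also aggregate at the very low concentration needed.

The fallback closes the same bridge by carbonyl coupling and sets out from 14. Reductive carbonylation of the aryl iodide (CO at 1 atm, Et3SiH, Pd(OAc)2 with 1,3-bis(diphenylphosphino)propane, Na2CO3, DMF) should give 3-(4-{2-[3-(benzyloxy)-4-(3-formylphenoxy)phenyl]ethyl}phenoxy)-4-methoxybenzaldehyde F1. A McMurry coupling with low-valent titanium from TiCl4 and Zn (pyridine, THF, reflux, slow addition) should then join the two formyl carbons. It is expected to give 16 together with the Z isomer of the macrocyclic stilbene F2. The fallback returns to the route at 16, and F2 is hydrogenated with it to 17 in step 11.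

**Step 8.** Transfer of the ortho-methoxy, formyl-substituted aryl group from boron to copper may be slow, so protodeboronation and oxidative hydroxylation of 13 could consume the boronic acid before the C–O bond forms.

The fallback abandons copper and makes the ring A–ring B ether by SNAr before the bibenzyl is assembled. It sets out from 4 and returns at 14:
- NaBH4 reduces 4 to [3-(benzyloxy)-4-(3-iodophenoxy)phenyl]methanol F3, and Ph3P·HBr converts this into {[3-(benzyloxy)-4-(3-iodophenoxy)phenyl]methyl}triphenylphosphonium bromide F4.
- In parallel, isovanillin with ethylene glycol and catalytic TsOH gives 5-(1,3-dioxolan-2-yl)-2-methoxyphenol F5. Its phenoxide displaces fluoride from 4-fluorobenzaldehyde (K2CO3, DMF, 120 °C) to give 4-[5-(1,3-dioxolan-2-yl)-2-methoxyphenoxy]benzaldehyde F6.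
- Wittig reaction of the ylide of F4 (KOt-Bu, THF) with F6 should give the stilbene acetal F7 as an E/Z mixture, and diimide reduction the bibenzyl acetal F8.
- Aqueous HCl in THF then frees the formyl group and delivers 14.

**Step 5.** The benzylic cation may be diverted under the acidic conditions into ether formation or Friedel–Crafts self-alkylation, or the silyl group may be lost.

The fallback separates activation from C–P bond formation and sets out from 7. Appel bromination (CBr4, PPh3, CH2Cl2, 0 °C) under neutral conditions gives [4-(bromomethyl)phenoxy]tri(propan-2-yl)silane F9. SN2 displacement with PPh3 in toluene at 80 °C then gives 8, where the route is rejoined.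

**Step 11.** Hydrogenolysis of the benzyl ether may stall after the alkene is saturated, for instance through catalyst poisoning by traces of iodide or phosphine carried over from step 10.

The fallback uses no heterogeneous catalyst and sets out from 16. Diimide (TsNHNH2, NaOAc, THF/H2O, reflux) saturates the bridge to give O-benzylpakyonol F10. BCl3 with pentamethylbenzene as cation scavenger (CH2Cl2, −78 °C) then cleaves the benzyl ether selectively in the presence of the methyl ether and gives 17.

## Further compounds

F1 | step 10 | 3-(4-{2-[3-(benzyloxy)-4-(3-formylphenoxy)phenyl]ethyl}phenoxy)-4-methoxybenzaldehyde | COc1ccc(C=O)cc1Oc1ccc(CCc2ccc(Oc3cccc(C=O)c3)c(OCc3ccccc3)c2)cc1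
F2 | step 10 | Z isomer of the macrocyclic stilbene 16 | COc1ccc(/C=C\c2cccc(Oc3ccc(CCc4ccc(O5)cc4)cc3OCc3ccccc3)c2)cc15
F3 | step 8 | [3-(benzyloxy)-4-(3-iodophenoxy)phenyl]methanol | OCc1ccc(Oc2cccc(I)c2)c(OCc2ccccc2)c1
F4 | step 8 | {[3-(benzyloxy)-4-(3-iodophenoxy)phenyl]methyl}triphenylphosphonium bromide | [Br-].Ic1cccc(Oc2ccc(C[P+](c3ccccc3)(c3ccccc3)c3ccccc3)cc2OCc2ccccc2)c1
F5 | step 8 | 5-(1,3-dioxolan-2-yl)-2-methoxyphenol | COc1ccc(cc1O)C1OCCO1
F6 | step 8 | 4-[5-(1,3-dioxolan-2-yl)-2-methoxyphenoxy]benzaldehyde | COc1ccc(cc1Oc1ccc(C=O)cc1)C1OCCO1
F7 | step 8 | stilbene acetal, 2-{3-[4-(2-{3-(benzyloxy)-4-(3-iodophenoxy)phenyl}ethenyl)phenoxy]-4-methoxyphenyl}-1,3-dioxolane (E/Z mixture) | COc1ccc(cc1Oc1ccc(C=Cc2ccc(Oc3cccc(I)c3)c(OCc3ccccc3)c2)cc1)C1OCCO1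
F8 | step 8 | bibenzyl acetal, 2-{3-[4-(2-{3-(benzyloxy)-4-(3-iodophenoxy)phenyl}ethyl)phenoxy]-4-methoxyphenyl}-1,3-dioxolane | COc1ccc(cc1Oc1ccc(CCc2ccc(Oc3cccc(I)c3)c(OCc3ccccc3)c2)cc1)C1OCCO1
F9 | step 5 | [4-(bromomethyl)phenoxy]tri(propan-2-yl)silane | CC(C)[Si](Oc1ccc(CBr)cc1)(C(C)C)C(C)C
F10 | step 11 | O-benzylpakyonol | COc1ccc2cc1Oc1ccc(cc1)CCc1ccc(c(OCc3ccccc3)c1)Oc1cccc(c1)CC2
A1 | alternative 1 | macrocyclic bromophenol, ring B dichlorinated, ring C as benzyl ether | Oc1c(Br)cc2cc1Oc1c(Cl)cc(cc1Cl)CCc1ccc(c(OCc3ccccc3)c1)Oc1cccc(c1)CC2
A2 | alternative 1 | open-chain bis-phenol with 3,5-dibromo-4-hydroxyphenyl ring A and 3,5-dichloro-4-hydroxyphenyl ring B | Oc1c(Br)cc(cc1Br)CCc1cccc(c1)Oc1ccc(cc1OCc1ccccc1)CCc1cc(Cl)c(O)c(Cl)c1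
A3 | alternative 2 | macrocyclic 6-aryloxycyclohex-2-enone (racemic) | COc1ccc2cc1Oc1ccc(cc1)CCC1=CC(=O)C(CC1)Oc1cccc(c1)CC2
A4 | alternative 2 | open-chain 6-bromo-3-alkylcyclohex-2-enone with free ring D phenol (racemic) | COc1ccc(cc1Oc1ccc(cc1)CCC1=CC(=O)C(Br)CC1)CCc1cccc(O)c1
A5 | alternative 3 | macrocyclic aryl ketone, ring C as mesylate | COc1ccc2cc1Oc1ccc(cc1)CCc1ccc(c(OS(C)(=O)=O)c1)Oc1cccc(c1)CC2=O
A6 | alternative 3 | open-chain arylacetyl chloride on ring D with 2-methoxyphenyl ring A, ring C as mesylate | COc1ccccc1Oc1ccc(cc1)CCc1ccc(c(OS(C)(=O)=O)c1)Oc1cccc(CC(Cl)=O)c1
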